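If I am to trust readings rather than a scheme, I begin with a balance of the reagent, which in the oak run is charged below the solid substrate, 8.8 mM against 11 mM, and so is the limiting reagent.

| setting | oak | amber | ochre |
|---|---|---|---|
| solid substrate | 11 mM | 11 mM | 15 mM |
| reagent | 8.8 mM | 8.80 mM | 6.00 mM |
| catalyst | 13 µM | 19 µM | 19 µM |
| remark | run made earlier |  |  |
| time |  | 6.0 h | 10 h |

- oak (time / min: target / %, isomer of the product / %): 20.0: 13.0, 13.0; 40.0: 21.1, 33.1; 60.0: 21.2, 43.4; 80.0: 20.7, 47.7; 120: 20.8, 50.3

(readings scatter by 0.5 percentage points)

- as a solid, counted per litre of solution: solid substrate
- the numbers in the tables scatter by 0.5 percentage points (one standard deviation)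
- at the start none of the solid substrate is in solution
- what has only dissolved of solid substrate counts as not reacted
- no earlier run changes the charge of catalyst; that part of a forecast is a guess

1. which one finishes higher in share of target in all that became target or isomer of the product ("neither" within 2 percentage points) (amber / ochre / neither)
2. share of target in all that became target or isomer of the product, amber
3. share of target in all that became target or isomer of the product, ochre

Counting one reagent for each product, the last oak reading, at 120 min, gives target plus isomer of the product 7.82 mM, which leaves 0.980 mM of reagent unspent while the sum is slowing, so I read the oak flask as coming to a balance, not as running dry. The ratio c(isomer of the product)/c(target) supports this: it climbs from 1.00 through 2.05 to 2.30 and 2.42, in shrinking steps. I therefore carry the end share, target over target plus isomer of the product at the last oak reading, 29.3%. Two products made from the same partners have a ratio at balance that contains no concentration of reagent, so under thermodynamic control I expect this share in amber and in ochre, whose smaller reagent charge and larger charge of solid substrate should change how much forms, not how it divides. I commit to 29.3% for each flask, and to neither.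

The weak link is whether the oak flask had reached its limit, since the share was still 30.3% at 80.0 min. That drift of 1 percentage point stands against a scatter of 0.5 points per reading, so the value may sit slightly lower. The comparison survives, provided the catalyst lasts, which is my guess: amber runs 3.00 times and ochre 5.00 times as long as the oak run, and I expect both to approach one limit.

The forecast said ochre, with 41% for amber and 53% for ochre, on the view that “the catalyst dies after a fixed number of turnovers”, which differs from my reckoning.

The flasks give 28.6% for amber and 28.6% for ochre, so the answer is neither.

    starting material + reagent ⇌ target (K = 760 M⁻¹, k = 0.101 M⁻¹ s⁻¹)
    starting material + reagent ⇌ isomer of the product (K = 1900 M⁻¹, k = 0.0417 M⁻¹ s⁻¹)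
    target + catalyst ⇌ isomer of the product + catalyst, rate k3*[catalyst]*[target] forward; the back reaction follows from the equilibrium constant (k = 87.0 M⁻¹ s⁻¹)
    solid substrate ⇌ starting material, rate k4*(cs4 - [starting material]) while solid is left; crystals form when [starting material] > cs4 (solubility = 8.80 mM, k = 9.14 × 10⁻⁴ s⁻¹)

In amber, the exchange between target and isomer of the product, taken by this step alone and both ways together, relaxes with a half-life of 0.0832 h at the asked time, far shorter than the 6.0 h of the run. The catalyst stands at 100% of its charge at that time, with target at 20.4% and isomer of the product at 51.0%. In the neighbour like amber but with 3.5 mM of reagent, the carried share gives 29.3%; the computed flask holds 8.67% of target and 21.7% of isomer of the product after 6.00 h, a share of 28.6%.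

The runs stem from a simulated flask on assumed constants; noise was put on by code.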